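All constants are made up; the flask was simulated.

13.7 min is how long initiator lasts on average in this flask, and the examination turns on that number.

    free monomer + initiator → living end + monomer in chains (k1 = 0.0036 L mol⁻¹ min⁻¹)
    initiator → spent initiator B (k2 = 0.040 min⁻¹)
    free monomer + living end → monomer in chains + living end, rate k3*[living end]*[free monomer] (k3 = 1.7 L mol⁻¹ min⁻¹)
    2 initiator → spent initiator A (k4 = 0.80 L mol⁻¹ min⁻¹)

free monomer 1.0 M; initiator 4.4 mol%; time 5.0 h

- two of one species on the left: rate k times its square, two consumed each time
- the average divides the monomer in chains by the number of chains begun, living and dead together
- run time (flask): 5.0 h

* whether the average number of monomer units in a chain (chains begun, living or dead) reaches 200 by 5.0 h (no / yes)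
* average number of monomer units in a chain (chains begun, living or dead) at 5.0 h

*What consumes initiator at the start?* Chain starting runs at 0.00360 min⁻¹, decay to spent initiator B at 0.040 min⁻¹, and pairing to spent initiator A at 0.0704 min⁻¹. Chain starting is the slowest.

*But pairing slows as initiator falls. What then?* Replace the curve by its mean. The mean life, the area under the initiator curve divided by its charge, is the logarithm of one plus pairing pace over first-order pace (0.0436 min⁻¹), divided by pairing pace. That gives 13.7 min.

*How many chains?* Starting pace times mean life gives 4.91 % of the charge, so 0.00216 M.

*The weak spot?* I held free monomer at its charge. With these ends present for one mean life, it would lose 5.02 %, and I take that as the rough size of the overstatement in my chain count.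

*And the length?* No step removes living ends, so free monomer falls pseudo-first-order, as if the ends had stood from one mean life onward. My reckoning gives 301, which is above 200.

The forecast says yes and 300, within 280 to 320: “Most of the initiator is lost to its own second-order and first-order decay within the first hour or so”.

The flask gives yes and 304. Its living end stands at 0.00209 M after 5.00 h, which is 4.76 % of the initiator charge, beside the 4.91 % from the mean life. In the flask with half the initiator, pairing starts at half the pace, so the mean life lengthens to 16.8 min. By the same reckoning, chains begun come to 0.00133 M and the length to 355. That flask ran to 356.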